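## Retrosynthetic overview

- The target is a single 14-membered carbocycle (ring atoms C1–C14; C2=C3 Z, C6=C7 E with the carboxyl on C7, C10=C11 E). Its only stereocentre, C14, carries the 1,1-disubstituted alkene carbon C15 of the side chain and lies two bonds from C2 (C14–C1–C2). With C2 written as an ester carbon, C14 is the beta-carbon of an enoate, so C14–C15 is made by a catalytic enantioselective conjugate alkenylation of an achiral enoate with an achiral 2-alkenyl boronate.
- The ring is closed last, at C8–C9: a C9 allylic sulfone anion adds to a Baylis–Hillman acetate (C6(OAc)–C7(=C8H2)CO2Me) with loss of acetate, which also sets 6E. Ester reduction, desulfonylation and re-oxidation then give the acid.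
- Between these two events the C2 ester is grown linearly: Still–Gennari olefination (2Z; adds C3, its methyl and C4), cyanomethyl homologation (C5, C6), Baylis–Hillman reaction (C7, C8, carboxyl carbon).
- The enoate (C1, C2, C9–C14) comes from geraniol by cleavage of the distal alkene and Horner–Wadsworth–Emmons reaction. The boronate (side chain from C15) comes from 6-methylhept-5-en-2-one through its kinetic enol triflate.

Key step: step 7

Assumption: (S)-BINAP is taken to direct the alkenyl group to the alpha-si face of the (E)-enoate, as BINAP–rhodium catalysts do with aryl donors on (E)-enoates; this face corresponds to R at C14.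

Remark: the centres formed without control at the epoxide carbon (3), the hemiacetal carbon (12), C6 (26–28) and C9 (29, 30) are all destroyed later, so these compounds are carried as mixtures. C-numbers in the text are the ring numbers of the target.

## Route

Step 1
Reactants: 1 geraniol
Product: 2 tert-butyl{[(2E)-3,7-dimethylocta-2,6-dien-1-yl]oxy}dimethylsilane
Conditions: TBSCl, imidazole, DMF, 0 °C to rt
Reagents that add atoms: tert-butyldimethylsilyl chloride, CC(C)(C)[Si](C)(C)Cl
Why: Imidazole-promoted silylation of a primary alcohol (silyl ether formation); no stereocentre is involved and the 2E alkene is untouched.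

Step 2
Reactants: 2 tert-butyl{[(2E)-3,7-dimethylocta-2,6-dien-1-yl]oxy}dimethylsilane
Product: 3 tert-butyl{[(2E)-5-(3,3-dimethyloxiran-2-yl)-3-methylpent-2-en-1-yl]oxy}dimethylsilane (racemic)
Conditions: mCPBA (1.05 equiv), NaHCO3, CH2Cl2, −20 to 0 °C
Reagents that add atoms: meta-chloroperoxybenzoic acid, O=C(OO)c1cccc(Cl)c1
Why: Prilezhaev epoxidation; the distal trisubstituted alkene is the more electron-rich one because the other is deactivated by the allylic silyloxy group, so it should react first, and the racemic epoxide centre is cleaved in step 3.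

Step 3
Reactants: 3 tert-butyl{[(2E)-5-(3,3-dimethyloxiran-2-yl)-3-methylpent-2-en-1-yl]oxy}dimethylsilane
Product: 4 (4E)-6-[(tert-butyldimethylsilyl)oxy]-4-methylhex-4-enal
Conditions: H5IO6, THF/Et2O, 0 °C, short reaction time
Reagents that add atoms: none
Why: Periodic acid opens the epoxide to the glycol and cleaves it in the same flask (Malaprade glycol cleavage) to the aldehyde and acetone; the short cold exposure should spare the primary silyl ether and the E alkene.

Step 4
Reactants: 4 (4E)-6-[(tert-butyldimethylsilyl)oxy]-4-methylhex-4-enal; 5 trimethyl phosphonoacetate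
Product: 6 methyl (2E,6E)-8-[(tert-butyldimethylsilyl)oxy]-6-methylocta-2,6-dienoate
Conditions: LiCl, DBU, MeCN, rt
Reagents that add atoms: none
Why: Horner–Wadsworth–Emmons olefination under Masamune–Roush conditions gives the E-disubstituted enoate from an unbranched aldehyde with a base too mild to affect the silyl ether.

Step 5
Reactants: 7 6-methylhept-5-en-2-one
Product: 9 6-methylhepta-1,5-dien-2-yl trifluoromethanesulfonate, via lithium 6-methylhepta-1,5-dien-2-olate 8 (not isolated)
Conditions: LiN(i-Pr)2, THF, −78 °C; then PhNTf2, −78 °C to rt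
Reagents that add atoms: N-phenylbis(trifluoromethanesulfonimide), O=S(=O)(N(c1ccccc1)S(=O)(=O)C(F)(F)F)C(F)(F)F
Why: Kinetic deprotonation of the methyl ketone by the hindered amide at −78 °C takes place at the methyl group, and O-triflation of enolate 8 gives the 1,1-disubstituted enol triflate (enol triflate formation).

Step 6
Reactants: 9 6-methylhepta-1,5-dien-2-yl trifluoromethanesulfonate
Product: 10 2-(6-methylhepta-1,5-dien-2-yl)-4,4,5,5-tetramethyl-1,3,2-dioxaborolane
Conditions: B2pin2, PdCl2(PPh3)2 (3 mol %), PPh3, KOPh, toluene, 50 °C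
Reagents that add atoms: bis(pinacolato)diboron, CC1(C)OB(OC1(C)C)B1OC(C)(C)C(C)(C)O1
Why: Miyaura borylation; zerovalent palladium inserts into the alkenyl C–OTf bond, phenoxide-assisted transmetalation with B2pin2 and reductive elimination give the alkenyl boronate with the alkene position retained.

Step 7
Reactants: 6 methyl (2E,6E)-8-[(tert-butyldimethylsilyl)oxy]-6-methylocta-2,6-dienoate; 10 2-(6-methylhepta-1,5-dien-2-yl)-4,4,5,5-tetramethyl-1,3,2-dioxaborolane
Product: 11 methyl (3R,6E)-8-[(tert-butyldimethylsilyl)oxy]-6-methyl-3-(6-methylhepta-1,5-dien-2-yl)oct-6-enoate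
Conditions: [Rh(cod)(OH)]2 (3 mol %), (S)-BINAP (7 mol %), 10 (2.5 equiv), KOH (20 mol %), 1,4-dioxane/H2O 10:1, 60 °C
Reagents that add atoms: none
Why: Hayashi–Miyaura asymmetric 1,4-addition: the monovalent rhodium hydroxide carrying (S)-BINAP transmetalates with boronate 10 to an alkenylrhodium species, the enoate C=C of 6 inserts into the Rh–C bond to give an oxa-pi-allyl rhodium enolate, and water protonates it to release 11 and return the hydroxide. The closest known reaction type is the rhodium/BINAP-catalysed conjugate addition of aryl- and alkenylboron reagents, 1-substituted vinyl donors included, to acyclic (E)-enoates and enones. No ring is closed. The new stereocentre C14 (C3 of 11) is controlled by the ligand alone: (S)-BINAP leaves one quadrant open so that the enoate binds through its alpha-si face, which places the alkenyl group on the face that gives R. The step needs 1,4- over 1,2-addition, reaction at the electron-poor alkene only, and transmetalation faster than protodeboronation; the first is inherent to organorhodium species, the second follows because the isolated trisubstituted alkenes do not insert, and the third is helped by the excess of 10, the small amount of KOH and the moderate temperature. The E geometry and the unbranched beta-substituent (C13H2) of 6 are the substrate features this catalyst class discriminates well.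

Step 8
Reactants: 11 methyl (3R,6E)-8-[(tert-butyldimethylsilyl)oxy]-6-methyl-3-(6-methylhepta-1,5-dien-2-yl)oct-6-enoate
Product: 13 (3R,6E)-8-[(tert-butyldimethylsilyl)oxy]-6-methyl-3-(6-methylhepta-1,5-dien-2-yl)oct-6-enal, via diisobutylaluminium hemiacetal 12 (not isolated)
Conditions: i-Bu2AlH (1.1 equiv), CH2Cl2, −78 °C; MeOH, then aqueous Rochelle salt
Reagents that add atoms: none
Why: Partial ester reduction; one equivalent of i-Bu2AlH at −78 °C stops at the tetrahedral aluminium hemiacetal 12, which collapses to the aldehyde on work-up, and C14 is beta to the carbonyl so it cannot epimerise.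

Step 9
Reactants: 13 (3R,6E)-8-[(tert-butyldimethylsilyl)oxy]-6-methyl-3-(6-methylhepta-1,5-dien-2-yl)oct-6-enal; 14 ethyl 2-[bis(2,2,2-trifluoroethoxy)phosphoryl]propanoate
Product: 15 ethyl (2Z,5R,8E)-10-[(tert-butyldimethylsilyl)oxy]-2,8-dimethyl-5-(6-methylhepta-1,5-dien-2-yl)deca-2,8-dienoate
Conditions: KN(SiMe3)2, 18-crown-6, THF, −78 °C
Reagents that add atoms: none
Why: Still–Gennari olefination; the bis(trifluoroethyl) phosphonate anion with a dissociated potassium counter-ion adds irreversibly and eliminates fast, which gives the Z trisubstituted enoate (C1 cis to the ester carbon C4) from an unbranched aldehyde.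

Step 10
Reactants: 15 ethyl (2Z,5R,8E)-10-[(tert-butyldimethylsilyl)oxy]-2,8-dimethyl-5-(6-methylhepta-1,5-dien-2-yl)deca-2,8-dienoate
Product: 16 (2Z,5R,8E)-10-[(tert-butyldimethylsilyl)oxy]-2,8-dimethyl-5-(6-methylhepta-1,5-dien-2-yl)deca-2,8-dien-1-ol
Conditions: i-Bu2AlH (2.5 equiv), CH2Cl2, −78 °C
Reagents that add atoms: none
Why: 1,2-Reduction of the conjugated ester by i-Bu2AlH gives the allylic alcohol without changing the alkene geometry or the silyl ether.

Step 11
Reactants: 16 (2Z,5R,8E)-10-[(tert-butyldimethylsilyl)oxy]-2,8-dimethyl-5-(6-methylhepta-1,5-dien-2-yl)deca-2,8-dien-1-ol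
Product: 17 tert-butyl{[(2E,6R,8Z)-10-bromo-3,9-dimethyl-6-(6-methylhepta-1,5-dien-2-yl)deca-2,8-dien-1-yl]oxy}dimethylsilane
Conditions: CBr4, PPh3, CH2Cl2, −20 to 0 °C
Reagents that add atoms: carbon tetrabromide, BrC(Br)(Br)Br
Why: Appel bromination converts the primary allylic alcohol into the bromide under neutral conditions at low temperature, which should preserve the Z geometry and avoid allylic transposition.

Step 12
Reactants: 17 tert-butyl{[(2E,6R,8Z)-10-bromo-3,9-dimethyl-6-(6-methylhepta-1,5-dien-2-yl)deca-2,8-dien-1-yl]oxy}dimethylsilane; 18 acetonitrile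
Product: 19 (4Z,7R,10E)-12-[(tert-butyldimethylsilyl)oxy]-4,10-dimethyl-7-(6-methylhepta-1,5-dien-2-yl)dodeca-4,10-dienenitrile
Conditions: 18 (5 equiv), n-BuLi, THF, −78 °C; then 17, −78 to −40 °C
Reagents that add atoms: none
Why: SN2 alkylation of lithioacetonitrile (in excess to suppress dialkylation) at the unhindered primary allylic carbon adds C5 and C6 and leaves the nitrile as a masked C6 aldehyde.

Step 13
Reactants: 19 (4Z,7R,10E)-12-[(tert-butyldimethylsilyl)oxy]-4,10-dimethyl-7-(6-methylhepta-1,5-dien-2-yl)dodeca-4,10-dienenitrile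
Product: 20 (4Z,7R,10E)-12-hydroxy-4,10-dimethyl-7-(6-methylhepta-1,5-dien-2-yl)dodeca-4,10-dienenitrile
Conditions: Bu4NF, THF, 0 °C
Reagents that add atoms: none
Why: Fluoride-mediated desilylation cleaves the primary silyl ether; the nitrile and the alkenes are inert.

Step 14
Reactants: 20 (4Z,7R,10E)-12-hydroxy-4,10-dimethyl-7-(6-methylhepta-1,5-dien-2-yl)dodeca-4,10-dienenitrile
Product: 21 (4Z,7R,10E)-12-bromo-4,10-dimethyl-7-(6-methylhepta-1,5-dien-2-yl)dodeca-4,10-dienenitrile
Conditions: CBr4, PPh3, CH2Cl2, −20 to 0 °C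
Reagents that add atoms: carbon tetrabromide, BrC(Br)(Br)Br
Why: Appel bromination of the primary allylic alcohol at C9 under neutral conditions keeps the 10E alkene in place.

Step 15
Reactants: 21 (4Z,7R,10E)-12-bromo-4,10-dimethyl-7-(6-methylhepta-1,5-dien-2-yl)dodeca-4,10-dienenitrile
Product: 22 (4Z,7R,10E)-4,10-dimethyl-7-(6-methylhepta-1,5-dien-2-yl)-12-(phenylsulfonyl)dodeca-4,10-dienenitrile
Conditions: PhSO2Na, DMF, rt
Reagents that add atoms: sodium benzenesulfinate, [Na+].[O-]S(=O)c1ccccc1
Why: SN2 S-alkylation of the sulfinate by the primary allylic bromide gives the allylic sulfone; it is installed here because sulfinate would otherwise attack the Baylis–Hillman acetate made later.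

Step 16
Reactants: 22 (4Z,7R,10E)-4,10-dimethyl-7-(6-methylhepta-1,5-dien-2-yl)-12-(phenylsulfonyl)dodeca-4,10-dienenitrile
Product: 24 (4Z,7R,10E)-4,10-dimethyl-7-(6-methylhepta-1,5-dien-2-yl)-12-(phenylsulfonyl)dodeca-4,10-dienal, via N-diisobutylaluminio aldimine 23 (not isolated)
Conditions: i-Bu2AlH (1.3 equiv), toluene, −78 °C; then 1 M HCl, 0 °C
Reagents that add atoms: water, O
Why: Nitrile-to-aldehyde reduction; i-Bu2AlH adds once to give the N-aluminio imine 23, which resists further reduction and is hydrolysed on acidic work-up, while the sulfone is not reduced at −78 °C.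

Step 17
Reactants: 24 (4Z,7R,10E)-4,10-dimethyl-7-(6-methylhepta-1,5-dien-2-yl)-12-(phenylsulfonyl)dodeca-4,10-dienal; 25 methyl acrylate
Product: 26 methyl (6Z,9R,12E)-3-hydroxy-6,12-dimethyl-2-methylidene-9-(6-methylhepta-1,5-dien-2-yl)-14-(phenylsulfonyl)tetradeca-6,12-dienoate (mixture of C3 epimers)
Conditions: DABCO (1 equiv), 25 (excess), MeOH, rt, several days
Reagents that add atoms: none
Why: Baylis–Hillman reaction; DABCO adds to the acrylate, the ammonium enolate adds to the unhindered aldehyde and loss of DABCO gives the alpha-methylene beta-hydroxy ester, the carbinol centre (C6) forming without control and being lost in step 19, and DABCO is too weak to deprotonate the sulfone.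

Step 18
Reactants: 26 methyl (6Z,9R,12E)-3-hydroxy-6,12-dimethyl-2-methylidene-9-(6-methylhepta-1,5-dien-2-yl)-14-(phenylsulfonyl)tetradeca-6,12-dienoate
Product: 27 methyl (6Z,9R,12E)-3-acetoxy-6,12-dimethyl-2-methylidene-9-(6-methylhepta-1,5-dien-2-yl)-14-(phenylsulfonyl)tetradeca-6,12-dienoate (mixture of C3 epimers)
Conditions: AcCl, pyridine, CH2Cl2, 0 °C
Reagents that add atoms: acetyl chloride, CC(=O)Cl
Why: O-Acylation of the secondary allylic alcohol without a nucleophilic catalyst (so no allylic transposition) installs the acetate leaving group.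

Step 19
Reactants: 27 methyl (6Z,9R,12E)-3-acetoxy-6,12-dimethyl-2-methylidene-9-(6-methylhepta-1,5-dien-2-yl)-14-(phenylsulfonyl)tetradeca-6,12-dienoate
Product: 29 methyl (1E,5Z,8R,11E)-5,11-dimethyl-8-(6-methylhepta-1,5-dien-2-yl)-13-(phenylsulfonyl)cyclotetradeca-1,5,11-triene-1-carboxylate as a mixture of sulfone epimers, via C9-lithiated sulfone 28 (not isolated)
Conditions: LiN(SiMe3)2 (1.1 equiv), THF (0.002 M), −78 °C to rt
Reagents that add atoms: none
Why: Intramolecular SN2' alkylation (conjugate addition then E1cB loss of acetate) of the sulfone-stabilised allylic carbanion 28 at C8 closes the 14-membered ring under high dilution; acetate leaves from the ester enolate through the conformer with the C5 chain anti to the ester, the usual course for acrylate-derived Baylis–Hillman acetates, which gives 6E, and the C9 epimers converge in step 21.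

Step 20
Reactants: 29 methyl (1E,5Z,8R,11E)-5,11-dimethyl-8-(6-methylhepta-1,5-dien-2-yl)-13-(phenylsulfonyl)cyclotetradeca-1,5,11-triene-1-carboxylate
Product: 30 [(1E,5Z,8R,11E)-5,11-dimethyl-8-(6-methylhepta-1,5-dien-2-yl)-13-(phenylsulfonyl)cyclotetradeca-1,5,11-trien-1-yl]methanol (mixture of sulfone epimers)
Conditions: i-Bu2AlH (2.5 equiv), CH2Cl2, −78 °C
Reagents that add atoms: none
Why: 1,2-Reduction of the conjugated ester by i-Bu2AlH gives the allylic alcohol and so removes the hydride-sensitive enoate before the desulfonylation.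

Step 21
Reactants: 30 [(1E,5Z,8R,11E)-5,11-dimethyl-8-(6-methylhepta-1,5-dien-2-yl)-13-(phenylsulfonyl)cyclotetradeca-1,5,11-trien-1-yl]methanol
Product: 31 [(1E,5Z,8R,11E)-5,11-dimethyl-8-(6-methylhepta-1,5-dien-2-yl)cyclotetradeca-1,5,11-trien-1-yl]methanol
Conditions: PdCl2(dppp) (10 mol %), LiBHEt3 (4 equiv), THF, 0 °C
Reagents that add atoms: none
Why: Palladium-catalysed reductive desulfonylation; zerovalent palladium ionises the allylic sulfone to a pi-allyl complex and hydride from LiBHEt3 is delivered to the less substituted terminus C9, which keeps C10=C11 in place with E geometry, and the alkoxide formed from the free alcohol is inert.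

Step 22
Reactants: 31 [(1E,5Z,8R,11E)-5,11-dimethyl-8-(6-methylhepta-1,5-dien-2-yl)cyclotetradeca-1,5,11-trien-1-yl]methanol
Product: 32 (1E,5Z,8R,11E)-5,11-dimethyl-8-(6-methylhepta-1,5-dien-2-yl)cyclotetradeca-1,5,11-triene-1-carbaldehyde
Conditions: MnO2, CH2Cl2, rt
Reagents that add atoms: none
Why: MnO2 oxidises only the primary allylic alcohol to the conjugated aldehyde, with no over-oxidation.

Step 23
Reactants: 32 (1E,5Z,8R,11E)-5,11-dimethyl-8-(6-methylhepta-1,5-dien-2-yl)cyclotetradeca-1,5,11-triene-1-carbaldehyde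
Product: 33 (1E,5Z,8R,11E)-5,11-dimethyl-8-(6-methylhepta-1,5-dien-2-yl)cyclotetradeca-1,5,11-triene-1-carboxylic acid
Conditions: NaClO2, NaH2PO4, 2-methylbut-2-ene, t-BuOH/H2O, rt
Reagents that add atoms: sodium chlorite, [Na+].[O-]Cl=O
Why: Pinnick oxidation converts the enal into the acid without touching or isomerising the alkenes, 2-methylbut-2-ene scavenging the hypochlorous acid formed.

## Compound list

1 | geraniol, (2E)-3,7-dimethylocta-2,6-dien-1-ol | CC(C)=CCC/C(C)=C/CO | starting material
2 | tert-butyl{[(2E)-3,7-dimethylocta-2,6-dien-1-yl]oxy}dimethylsilane | CC(C)=CCC/C(C)=C/CO[Si](C)(C)C(C)(C)C | intermediate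
3 | tert-butyl{[(2E)-5-(3,3-dimethyloxiran-2-yl)-3-methylpent-2-en-1-yl]oxy}dimethylsilane, racemic | CC1(C)OC1CC/C(C)=C/CO[Si](C)(C)C(C)(C)C | intermediate
4 | (4E)-6-[(tert-butyldimethylsilyl)oxy]-4-methylhex-4-enal | O=CCC/C(C)=C/CO[Si](C)(C)C(C)(C)C | intermediate
5 | trimethyl phosphonoacetate | COC(=O)CP(=O)(OC)OC | starting material
6 | methyl (2E,6E)-8-[(tert-butyldimethylsilyl)oxy]-6-methylocta-2,6-dienoate | COC(=O)/C=C/CC/C(C)=C/CO[Si](C)(C)C(C)(C)C | intermediate
7 | 6-methylhept-5-en-2-one | CC(C)=CCCC(C)=O | starting material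
8 | lithium 6-methylhepta-1,5-dien-2-olate (not isolated) | [Li+].C=C([O-])CCC=C(C)C | intermediate
9 | 6-methylhepta-1,5-dien-2-yl trifluoromethanesulfonate | C=C(CCC=C(C)C)OS(=O)(=O)C(F)(F)F | intermediate
10 | 2-(6-methylhepta-1,5-dien-2-yl)-4,4,5,5-tetramethyl-1,3,2-dioxaborolane | C=C(CCC=C(C)C)B1OC(C)(C)C(C)(C)O1 | intermediate
11 | methyl (3R,6E)-8-[(tert-butyldimethylsilyl)oxy]-6-methyl-3-(6-methylhepta-1,5-dien-2-yl)oct-6-enoate | C=C(CCC=C(C)C)[C@@H](CC(=O)OC)CC/C(C)=C/CO[Si](C)(C)C(C)(C)C | intermediate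
12 | diisobutylaluminium hemiacetal of 11 (not isolated; hemiacetal carbon unassigned) | C=C(CCC=C(C)C)[C@@H](CC(OC)O[Al](CC(C)C)CC(C)C)CC/C(C)=C/CO[Si](C)(C)C(C)(C)C | intermediate
13 | (3R,6E)-8-[(tert-butyldimethylsilyl)oxy]-6-methyl-3-(6-methylhepta-1,5-dien-2-yl)oct-6-enal | C=C(CCC=C(C)C)[C@@H](CC=O)CC/C(C)=C/CO[Si](C)(C)C(C)(C)C | intermediate
14 | ethyl 2-[bis(2,2,2-trifluoroethoxy)phosphoryl]propanoate | CCOC(=O)C(C)P(=O)(OCC(F)(F)F)OCC(F)(F)F | starting material
15 | ethyl (2Z,5R,8E)-10-[(tert-butyldimethylsilyl)oxy]-2,8-dimethyl-5-(6-methylhepta-1,5-dien-2-yl)deca-2,8-dienoate | C=C(CCC=C(C)C)[C@@H](C/C=C(/C)C(=O)OCC)CC/C(C)=C/CO[Si](C)(C)C(C)(C)C | intermediate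
16 | (2Z,5R,8E)-10-[(tert-butyldimethylsilyl)oxy]-2,8-dimethyl-5-(6-methylhepta-1,5-dien-2-yl)deca-2,8-dien-1-ol | C=C(CCC=C(C)C)[C@@H](C/C=C(/C)CO)CC/C(C)=C/CO[Si](C)(C)C(C)(C)C | intermediate
17 | tert-butyl{[(2E,6R,8Z)-10-bromo-3,9-dimethyl-6-(6-methylhepta-1,5-dien-2-yl)deca-2,8-dien-1-yl]oxy}dimethylsilane | C=C(CCC=C(C)C)[C@@H](C/C=C(/C)CBr)CC/C(C)=C/CO[Si](C)(C)C(C)(C)C | intermediate
18 | acetonitrile | CC#N | starting material
19 | (4Z,7R,10E)-12-[(tert-butyldimethylsilyl)oxy]-4,10-dimethyl-7-(6-methylhepta-1,5-dien-2-yl)dodeca-4,10-dienenitrile | C=C(CCC=C(C)C)[C@@H](C/C=C(/C)CCC#N)CC/C(C)=C/CO[Si](C)(C)C(C)(C)C | intermediate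
20 | (4Z,7R,10E)-12-hydroxy-4,10-dimethyl-7-(6-methylhepta-1,5-dien-2-yl)dodeca-4,10-dienenitrile | C=C(CCC=C(C)C)[C@@H](C/C=C(/C)CCC#N)CC/C(C)=C/CO | intermediate
21 | (4Z,7R,10E)-12-bromo-4,10-dimethyl-7-(6-methylhepta-1,5-dien-2-yl)dodeca-4,10-dienenitrile | C=C(CCC=C(C)C)[C@@H](C/C=C(/C)CCC#N)CC/C(C)=C/CBr | intermediate
22 | (4Z,7R,10E)-4,10-dimethyl-7-(6-methylhepta-1,5-dien-2-yl)-12-(phenylsulfonyl)dodeca-4,10-dienenitrile | C=C(CCC=C(C)C)[C@@H](C/C=C(/C)CCC#N)CC/C(C)=C/CS(=O)(=O)c1ccccc1 | intermediate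
23 | N-diisobutylaluminio aldimine of 24 (not isolated) | C=C(CCC=C(C)C)[C@@H](C/C=C(/C)CCC=N[Al](CC(C)C)CC(C)C)CC/C(C)=C/CS(=O)(=O)c1ccccc1 | intermediate
24 | (4Z,7R,10E)-4,10-dimethyl-7-(6-methylhepta-1,5-dien-2-yl)-12-(phenylsulfonyl)dodeca-4,10-dienal | C=C(CCC=C(C)C)[C@@H](C/C=C(/C)CCC=O)CC/C(C)=C/CS(=O)(=O)c1ccccc1 | intermediate
25 | methyl acrylate | C=CC(=O)OC | starting material
26 | methyl (6Z,9R,12E)-3-hydroxy-6,12-dimethyl-2-methylidene-9-(6-methylhepta-1,5-dien-2-yl)-14-(phenylsulfonyl)tetradeca-6,12-dienoate, C3 epimers | C=C(CCC=C(C)C)[C@@H](C/C=C(/C)CCC(O)C(=C)C(=O)OC)CC/C(C)=C/CS(=O)(=O)c1ccccc1 | intermediate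
27 | methyl (6Z,9R,12E)-3-acetoxy-6,12-dimethyl-2-methylidene-9-(6-methylhepta-1,5-dien-2-yl)-14-(phenylsulfonyl)tetradeca-6,12-dienoate, C3 epimers | C=C(CCC=C(C)C)[C@@H](C/C=C(/C)CCC(OC(C)=O)C(=C)C(=O)OC)CC/C(C)=C/CS(=O)(=O)c1ccccc1 | intermediate
28 | 27 lithiated at the sulfonyl-bearing carbon C9 (not isolated) | C=C(CCC=C(C)C)[C@@H](C/C=C(/C)CCC(OC(C)=O)C(=C)C(=O)OC)CC/C(C)=C/C([Li])S(=O)(=O)c1ccccc1 | intermediate
29 | methyl (1E,5Z,8R,11E)-5,11-dimethyl-8-(6-methylhepta-1,5-dien-2-yl)-13-(phenylsulfonyl)cyclotetradeca-1,5,11-triene-1-carboxylate, C13 epimers | C=C(CCC=C(C)C)[C@H]1C/C=C(/C)CC/C=C(/C(=O)OC)CC(S(=O)(=O)c2ccccc2)/C=C(\C)CC1 | intermediate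
30 | [(1E,5Z,8R,11E)-5,11-dimethyl-8-(6-methylhepta-1,5-dien-2-yl)-13-(phenylsulfonyl)cyclotetradeca-1,5,11-trien-1-yl]methanol, C13 epimers | C=C(CCC=C(C)C)[C@H]1C/C=C(/C)CC/C=C(/CO)CC(S(=O)(=O)c2ccccc2)/C=C(\C)CC1 | intermediate
31 | [(1E,5Z,8R,11E)-5,11-dimethyl-8-(6-methylhepta-1,5-dien-2-yl)cyclotetradeca-1,5,11-trien-1-yl]methanol | C=C(CCC=C(C)C)[C@H]1C/C=C(/C)CC/C=C(/CO)CC/C=C(\C)CC1 | intermediate
32 | (1E,5Z,8R,11E)-5,11-dimethyl-8-(6-methylhepta-1,5-dien-2-yl)cyclotetradeca-1,5,11-triene-1-carbaldehyde | C=C(CCC=C(C)C)[C@H]1C/C=C(/C)CC/C=C(/C=O)CC/C=C(\C)CC1 | intermediate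
33 | (1E,5Z,8R,11E)-5,11-dimethyl-8-(6-methylhepta-1,5-dien-2-yl)cyclotetradeca-1,5,11-triene-1-carboxylic acid | C=C(CCC=C(C)C)[C@H]1C/C=C(/C)CC/C=C(/C(=O)O)CC/C=C(\C)CC1 | target

## Step count and risks

Total steps: 23. Longest linear sequence: 21 steps (steps 1–4 and 7–23, from geraniol); steps 5–6 form the convergent branch.

Steps most likely to fail:

1. Step 7. Transmetalation of the hindered 1,1-disubstituted alkenyl boronate may be slow, so that protodeboronation and ester hydrolysis overtake the conjugate addition, or the ligand may discriminate the enoate faces insufficiently with this donor.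
Fallback (sets out from 6 and 7, comes back at 11): auxiliary-controlled cuprate addition in place of catalysis. LiOH in THF/H2O would convert 6 into (2E,6E)-8-[(tert-butyldimethylsilyl)oxy]-6-methylocta-2,6-dienoic acid F1. PivCl/Et3N would give the pivalic mixed anhydride F2, which with (S)-4-phenyloxazolidin-2-one, LiCl and Et3N would give the N-enoyl oxazolidinone F3. Ketone 7 and 2,4,6-triisopropylbenzenesulfonyl hydrazide would give the hydrazone F4. A Shapiro reaction (n-BuLi, 2 equiv, THF, −78 to 0 °C) would then give 2-lithio-6-methylhepta-1,5-diene F5. After transmetalation with MgBr2·OEt2 and CuBr·SMe2, the alkenyl copper reagent would add to F3 at −78 °C anti to the phenyl group of the magnesium-chelated syn-s-cis imide, giving the (3R)-adduct F6. MeOMgBr in MeOH/THF would then release ester 11 and the auxiliary.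

2. Step 19. Intermolecular alkylation (oligomerisation) may compete with closure of the 14-membered ring, or acetate may leave through the other enolate conformer and give the 6Z alkene.
Fallback (sets out from 26, comes back at 29): fix the alkene geometry before ring closure and close by direct SN2 displacement. NBS/Me2S (CH2Cl2, 0 °C) would convert alcohol 26, with allylic transposition, into the primary allylic bromide methyl (2Z,6Z,9R,12E)-2-(bromomethyl)-6,12-dimethyl-9-(6-methylhepta-1,5-dien-2-yl)-14-(phenylsulfonyl)tetradeca-2,6,12-trienoate F7, in which C5 is already trans to the ester. LiN(SiMe3)2 under high dilution would then alkylate the sulfone anion at the CH2Br carbon, the established way of closing 14-membered terpenoid rings, to give 29.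

3. Step 17. The amine-catalysed addition to an enolisable aliphatic aldehyde may stall over days while the aldehyde is consumed by self-aldol condensation.
Fallback (sets out from 24, comes back at 26): a stoichiometric alpha-metallated acrylate in place of amine catalysis. Hydroalumination of methyl propiolate with i-Bu2AlH in THF/HMPA at 0 °C would give methyl 2-(diisobutylalumanyl)prop-2-enoate F8, which should add to aldehyde 24 within hours and give 26 after aqueous work-up.

## Further compounds

F1 | step 7 | (2E,6E)-8-[(tert-butyldimethylsilyl)oxy]-6-methylocta-2,6-dienoic acid | O=C(O)/C=C/CC/C(C)=C/CO[Si](C)(C)C(C)(C)C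
F2 | step 7 | (2E,6E)-8-[(tert-butyldimethylsilyl)oxy]-6-methylocta-2,6-dienoic pivalic anhydride | CC(C)(C)C(=O)OC(=O)/C=C/CC/C(C)=C/CO[Si](C)(C)C(C)(C)C
F3 | step 7 | (4S)-3-[(2E,6E)-8-[(tert-butyldimethylsilyl)oxy]-6-methylocta-2,6-dienoyl]-4-phenyloxazolidin-2-one | O=C(/C=C/CC/C(C)=C/CO[Si](C)(C)C(C)(C)C)N1[C@@H](c2ccccc2)COC1=O
F4 | step 7 | (E)-N'-(6-methylhept-5-en-2-ylidene)-2,4,6-triisopropylbenzenesulfonohydrazide | CC(C)=CCC/C(C)=N/NS(=O)(=O)c1c(C(C)C)cc(C(C)C)cc1C(C)C
F5 | step 7 | 2-lithio-6-methylhepta-1,5-diene | [Li]C(=C)CCC=C(C)C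
F6 | step 7 | (4S)-3-[(3R,6E)-8-[(tert-butyldimethylsilyl)oxy]-6-methyl-3-(6-methylhepta-1,5-dien-2-yl)oct-6-enoyl]-4-phenyloxazolidin-2-one | C=C(CCC=C(C)C)[C@@H](CC(=O)N1[C@@H](c2ccccc2)COC1=O)CC/C(C)=C/CO[Si](C)(C)C(C)(C)C
F7 | step 19 | methyl (2Z,6Z,9R,12E)-2-(bromomethyl)-6,12-dimethyl-9-(6-methylhepta-1,5-dien-2-yl)-14-(phenylsulfonyl)tetradeca-2,6,12-trienoate | C=C(CCC=C(C)C)[C@@H](C/C=C(/C)CC/C=C(/C(=O)OC)CBr)CC/C(C)=C/CS(=O)(=O)c1ccccc1
F8 | step 17 | methyl 2-(diisobutylalumanyl)prop-2-enoate | C=C([Al](CC(C)C)CC(C)C)C(=O)OC
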